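(The readings were generated by integration from invented constants; the scatter is artificial.)

The south-west run lost solid substrate along a nearly straight line, while its target never read above 0.6%. The east flask, asked about at a later time, has begun the same way.

| flask | solid substrate | acid | protic impurity | remark | time |
|---|---|---|---|---|---|
| east | 0.13 M | 0.013 M | 0.026 M | the very flask that is asked about, followed so far |  |
| south-west | 0.20 M | 0.013 M | 0.026 M | run made earlier |  |
| flask | 0.13 M | 0.0130 M | 0.0260 M |  | 5.0 min |

east run (percent of the solid substrate charged)

| time / s | solid substrate / % | target / % |
|---|---|---|
| 10.0 | 99.3 | 0.3 |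
| 20.0 | 98.4 | 0.2 |
| 30.0 | 98.7 | 0 |
| 40.0 | 97.4 | 0.5 |
| 50.0 | 97.6 | 0 |

south-west run (percent of the solid substrate charged)

| time / min | solid substrate / % | target / % |
|---|---|---|
| 0.333 | 98.9 | 0.2 |
| 0.833 | 98.3 | 0.6 |
| 1.50 | 96.6 | 0.4 |
| 2.50 | 95.2 | 0.3 |
| 4.00 | 92.4 | 0.5 |

(standard deviation of a reading: 0.3 percentage points)

* part of the solid substrate that has reacted (what has only dissolved counts as not reacted) at 5.0 min
* pH of the solution at 5.0 min

- acid is the free proton; pH is minus the decimal logarithm of its molar concentration
- as a solid, counted per litre of solution: solid substrate
- at the start none of the solid substrate is in solution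
- what has only dissolved of solid substrate counts as not reacted

The reckoning here follows the rate. Over its whole run the south-west flask lost solid at 3.80 mM/min, and the east flask at 3.74 mM/min. The charges stand in a ratio of 0.650 but these rates, read over spans of different length, in one of 0.984, so the readings show no rate that follows the loading. Time might slow it: the south-west rate reads 4.08 mM/min up to 0.833 min and 3.73 mM/min between 2.50 min and 4.00 min, a factor of 0.914. That early rate rests on a loss of 1.7 percentage points read with a scatter of 0.3 points, so the factor is no firm slowing.

As a first round, the east flask at 3.80 mM/min for 5.0 min loses 19.0 mM, or 14.6% of its charge. The second round puts that loss back in. It is not appearing as target, and the protic impurity is the likely taker. Dividing c(protic impurity) by the rate gives 6.84 min, the spending time: how long this limiting reagent lasts at one impurity per substrate lost. It is longer than the asked time, so the line stands and the reckoning stays at 14.6%.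

The forecast gives 14.8% reacted, more than the 14.6% reckoned here, and a pH of 1.89, with the remark: “The absolute rate is therefore the same at both loadings”.

The flask gives 13.6% and a pH of 1.89.

    starting material + acid → weak acid + acid + target (k = 0.420 /M/s)
    weak acid ⇌ conjugate base + acid, settled at all times (K = 2.50 × 10⁻⁶ M)
    starting material → weak acid + target (k = 0.00130 /s)
    2 starting material → homo dimer (k = 0.00990 /M/s)
    starting material + protic impurity → quenched substrate (k = 3.60 /M/s)
    solid substrate ⇌ starting material, rate k6*(cs6 - [starting material]) while solid is left; crystals form when [starting material] > cs6 (solubility = 4.20 mM, k = 0.0190 /s)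

Beside the reacted part of the east flask, 0.951% of the charge stands dissolved as starting material at 5.00 min, and the answer does not count it. The east flask then keeps 39% of its protic impurity, where the spending time reckons 26.9%. The same flask read at 12 min is past the spending time. The straight line reckons 35.1% there, and that flask stands at 25.5%, with 1.7% of the protic impurity left, quenched substrate at 19.7% and target at 5.86%.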